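**Retrosynthetic overview**
1. Last bond: the allylic C–O bond of the (E)-4-hydroxyprenyl chain, made by hydroxylating one of the two equivalent prenyl groups of the fully deprotected 3',5'-diprenyl flavone.
2. Ring C is the only ring that is built. It is closed last through the O1–C2 bond by cyclodehydration of a 2-methoxy-1,3-diketone whose single free phenol lies para to the ring A methoxy group.
3. That phenol (the later O1) is installed by carbonyl-directed C–H oxygenation of a ring A α-methoxy ketone; this fixes the 6-methoxy rather than the 8-methoxy pattern.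
4. The diketone comes from a crossed Claisen condensation of the ring A ketone (2-methoxyresorcinol, MOM protection, ortho-lithiation/acylation) with a ring B benzoate.
5. The ring B benzoate comes from double ortho C-prenylation of methyl 4-hydroxybenzoate, then MOM protection.

Assumption: dodoviscin G has no stereocentre, so "single enantiomer" is taken to mean the single (E)-isomer of the 4-hydroxy-3-methylbut-2-enyl chain shown in the SMILES.

**Route**

Step 1
Reactants: 1 2-methoxybenzene-1,3-diol
Product: 2 2-methoxy-1,3-bis(methoxymethoxy)benzene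
Conditions: NaH (2.4 equiv), MOMCl (2.4 equiv), DMF, 0 °C → rt
Reagents that add atoms: chloromethyl methyl ether, COCCl
Why: Williamson-type O-alkylation of both sodium phenoxides gives the bis-MOM ether, whose acetal oxygens direct the next lithiation and survive every basic step.

Step 2
Reactants: 2 2-methoxy-1,3-bis(methoxymethoxy)benzene; 3 N,2-dimethoxy-N-methylacetamide
Product: 5 2-methoxy-1-[3-methoxy-2,4-bis(methoxymethoxy)phenyl]ethan-1-one, via aryllithium 4 (not isolated)
Conditions: n-BuLi (1.1 equiv), TMEDA, THF, 0 °C, 1 h; then 3, −78 → 0 °C; then H2O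
Reagents that add atoms: none
Why: Directed ortho-metalation next to an OMOM group (the two such positions are equivalent, and the third ring C–H has no directing neighbour) followed by Weinreb ketone synthesis, in which the chelated tetrahedral adduct prevents over-addition.

Step 3
Reactants: 5 2-methoxy-1-[3-methoxy-2,4-bis(methoxymethoxy)phenyl]ethan-1-one
Product: 7 1-[6-hydroxy-3-methoxy-2,4-bis(methoxymethoxy)phenyl]-2-methoxyethan-1-one, via arylboronate 6 (not isolated)
Conditions: [Ir(OMe)(cod)]2 (2.5 mol%), AsPh3 (10 mol%), B2pin2 (1.2 equiv), octane, 120 °C; then 30% H2O2, THF/pH 7 phosphate buffer, 0 °C → rt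
Reagents that add atoms: hydrogen peroxide, OO
Why: Carbonyl-directed iridium-catalysed ortho C–H borylation (the ketone oxygen binds the AsPh3-ligated iridium boryl and delivers boron to the only C–H ortho to the acyl group) followed by oxidation of the C–B bond puts the phenol para to the methoxy group, which is the future O1.

Step 4
Reactants: 8 methyl 4-hydroxybenzoate; 9 1-bromo-3-methylbut-2-ene
Product: 10 methyl 4-hydroxy-3,5-bis(3-methylbut-2-en-1-yl)benzoate
Conditions: NaH (2.2 equiv), 9 (2.3 equiv), toluene, 0 °C → rt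
Reagents that add atoms: none
Why: ortho-Selective C-alkylation of the tightly ion-paired sodium phenoxide in a non-polar solvent (C-prenylation, then rearomatisation), run twice in one pot, gives the 3,5-diprenyl phenol in modest yield; O-prenyl and mono-prenyl material is separated and the latter recycled.

Step 5
Reactants: 10 methyl 4-hydroxy-3,5-bis(3-methylbut-2-en-1-yl)benzoate
Product: 11 methyl 4-(methoxymethoxy)-3,5-bis(3-methylbut-2-en-1-yl)benzoate
Conditions: NaH (1.3 equiv), MOMCl (1.3 equiv), DMF, 0 °C → rt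
Reagents that add atoms: chloromethyl methyl ether, COCCl
Why: Williamson-type MOM protection of the hindered phenoxide removes the acidic proton that would otherwise deactivate the ester as an acyl donor in the Claisen condensation.

Step 6
Reactants: 7 1-[6-hydroxy-3-methoxy-2,4-bis(methoxymethoxy)phenyl]-2-methoxyethan-1-one; 11 methyl 4-(methoxymethoxy)-3,5-bis(3-methylbut-2-en-1-yl)benzoate
Product: 12 1-[6-hydroxy-3-methoxy-2,4-bis(methoxymethoxy)phenyl]-2-methoxy-3-[4-(methoxymethoxy)-3,5-bis(3-methylbut-2-en-1-yl)phenyl]propane-1,3-dione (racemic at C2, enolisable)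
Conditions: LiN(SiMe3)2 (3.5 equiv), THF, −78 → 50 °C; then AcOH
Reagents that add atoms: none
Why: Crossed Claisen condensation in which the phenoxide-enolate of 7 attacks the ester carbonyl of 11 (unhindered, its ortho positions are C–H), driven by deprotonation of the acidic 1,3-diketone product.

Step 7
Reactants: 12 the 2-methoxy-1,3-diketone of step 6
Product: 14 5,7-dihydroxy-2-[4-hydroxy-3,5-bis(3-methylbut-2-en-1-yl)phenyl]-3,6-dimethoxy-4H-chromen-4-one, via tris-MOM flavone 13 (not isolated)
Conditions: p-TsOH·H2O (0.1 equiv), THF, rt, 1 h; then HCl (3 M in MeOH), 45 °C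
Reagents that add atoms: none
Why: Acid-catalysed cyclodehydration of a 2-hydroxyaryl 1,3-diketone (flavone synthesis): the only free phenol adds to the ring B carbonyl and the tertiary benzylic hemiketal should lose water under mild acid before any MOM group is cleaved, which locks the 6-methoxy pattern, after which methanolic HCl hydrolyses the three MOM acetals; C2 of 12 becomes sp2, so its configuration does not matter.

Step 8
Reactants: 14 5,7-dihydroxy-2-[4-hydroxy-3,5-bis(3-methylbut-2-en-1-yl)phenyl]-3,6-dimethoxy-4H-chromen-4-one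
Product: 15 dodoviscin G, 5,7-dihydroxy-2-{4-hydroxy-3-[(2E)-4-hydroxy-3-methylbut-2-en-1-yl]-5-(3-methylbut-2-en-1-yl)phenyl}-3,6-dimethoxy-4H-chromen-4-one
Conditions: SeO2 (0.2 equiv), t-BuOOH (5.5 M in decane, 0.7 equiv), CH2Cl2/THF (4:1), 0 °C → rt, stopped at about 55% conversion, 14 recovered and recycled
Reagents that add atoms: tert-butyl hydroperoxide, CC(C)(C)OO
Why: Proposed new method: a substoichiometric-SeO2/t-BuOOH Riley hydroxylation run on the unprotected triphenol and arrested at mono-oxidation by limiting the peroxide; tetravalent selenium adds to the less substituted alkene carbon in an ene step that takes hydrogen from the methyl trans to the benzylic chain, and the [2,3]-sigmatropic shift of the allylseleninic acid returns the double bond with E geometry and creates the C–O bond; the two prenyl groups are equivalent by rotation about the C2–C1' bond, so either gives 15 and the mono/bis ratio is only statistical (about 40% of 15 per pass is expected); the three phenols (one chelated to the carbonyl, one a vinylogous acid, one para to the electron-poor chromenone, no catechol) are expected to resist this non-radical oxidant; the closest known reaction type is the catalytic SeO2/t-BuOOH allylic hydroxylation of O-protected prenylarenes and terpenes.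

**Compound list**
1 | 2-methoxybenzene-1,3-diol (2-methoxyresorcinol) | COc1c(O)cccc1O | starting material
2 | 2-methoxy-1,3-bis(methoxymethoxy)benzene | COCOc1cccc(OCOC)c1OC | intermediate
3 | N,2-dimethoxy-N-methylacetamide | COCC(=O)N(C)OC | starting material
4 | [3-methoxy-2,4-bis(methoxymethoxy)phenyl]lithium | [Li]c1ccc(OCOC)c(OC)c1OCOC | intermediate
5 | 2-methoxy-1-[3-methoxy-2,4-bis(methoxymethoxy)phenyl]ethan-1-one | COCC(=O)c1ccc(OCOC)c(OC)c1OCOC | intermediate
6 | 2-methoxy-1-[3-methoxy-2,4-bis(methoxymethoxy)-6-(4,4,5,5-tetramethyl-1,3,2-dioxaborolan-2-yl)phenyl]ethan-1-one | COCC(=O)c1c(B2OC(C)(C)C(C)(C)O2)cc(OCOC)c(OC)c1OCOC | intermediate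
7 | 1-[6-hydroxy-3-methoxy-2,4-bis(methoxymethoxy)phenyl]-2-methoxyethan-1-one | COCC(=O)c1c(O)cc(OCOC)c(OC)c1OCOC | intermediate
8 | methyl 4-hydroxybenzoate | COC(=O)c1ccc(O)cc1 | starting material
9 | 1-bromo-3-methylbut-2-ene (prenyl bromide) | CC(C)=CCBr | starting material
10 | methyl 4-hydroxy-3,5-bis(3-methylbut-2-en-1-yl)benzoate | COC(=O)c1cc(CC=C(C)C)c(O)c(CC=C(C)C)c1 | intermediate
11 | methyl 4-(methoxymethoxy)-3,5-bis(3-methylbut-2-en-1-yl)benzoate | COCOc1c(CC=C(C)C)cc(C(=O)OC)cc1CC=C(C)C | intermediate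
12 | 1-[6-hydroxy-3-methoxy-2,4-bis(methoxymethoxy)phenyl]-2-methoxy-3-[4-(methoxymethoxy)-3,5-bis(3-methylbut-2-en-1-yl)phenyl]propane-1,3-dione (racemic) | COC(C(=O)c1c(O)cc(OCOC)c(OC)c1OCOC)C(=O)c1cc(CC=C(C)C)c(OCOC)c(CC=C(C)C)c1 | intermediate
13 | 3,6-dimethoxy-5,7-bis(methoxymethoxy)-2-[4-(methoxymethoxy)-3,5-bis(3-methylbut-2-en-1-yl)phenyl]-4H-chromen-4-one | COc1c(OCOC)cc2oc(-c3cc(CC=C(C)C)c(OCOC)c(CC=C(C)C)c3)c(OC)c(=O)c2c1OCOC | intermediate
14 | 5,7-dihydroxy-2-[4-hydroxy-3,5-bis(3-methylbut-2-en-1-yl)phenyl]-3,6-dimethoxy-4H-chromen-4-one | COc1c(O)cc2oc(-c3cc(CC=C(C)C)c(O)c(CC=C(C)C)c3)c(OC)c(=O)c2c1O | intermediate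
15 | dodoviscin G | COc1c(O)cc2oc(-c3cc(CC=C(C)C)c(O)c(C/C=C(\C)CO)c3)c(OC)c(=O)c2c1O | target

**Step count and risks**
Total steps: 8. Longest linear sequence: 6 (steps 1, 2, 3, 6, 7, 8).

Step 3 is at risk because the ketone in 5 is hindered and flanked by Lewis-basic acetals, so borylation may be slow or go ortho to OMOM instead. The fallback sets out from 2 and uses known chemistry, one step longer. Sterically controlled borylation with [Ir(OMe)(cod)]2, 4,4'-di-tert-butyl-2,2'-bipyridine and B2pin2 at the only unhindered C–H gives 2-[4-methoxy-3,5-bis(methoxymethoxy)phenyl]-4,4,5,5-tetramethyl-1,3,2-dioxaborolane F1. Oxidation with H2O2 gives 4-methoxy-3,5-bis(methoxymethoxy)phenol F2. NBS in MeCN at −20 °C brominates ortho to the hydroxyl to give 2-bromo-4-methoxy-3,5-bis(methoxymethoxy)phenol F3. n-BuLi (2.2 equiv) in THF at −78 °C gives lithium 2-lithio-4-methoxy-3,5-bis(methoxymethoxy)phenolate F4, which is acylated by 3 and so comes back to the route at 7.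

Step 6 is at risk because the α-methoxy enolate of a di-ortho-substituted aryl ketone is a weak nucleophile and the benzoate is electron-rich, so the intermolecular Claisen may stall. The fallback sets out from 11 (with 7) and makes the C–C bond intramolecularly, two steps longer. LiOH in THF/MeOH/H2O hydrolyses 11 to 4-(methoxymethoxy)-3,5-bis(3-methylbut-2-en-1-yl)benzoic acid F5. EDC·HCl and DMAP esterify F5 with the phenol of 7 to give 2-(methoxyacetyl)-4-methoxy-3,5-bis(methoxymethoxy)phenyl 4-(methoxymethoxy)-3,5-bis(3-methylbut-2-en-1-yl)benzoate F6. KOt-Bu in THF then effects the Baker–Venkataraman O-to-C acyl shift, which comes back to the route at 12.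

Step 8, the proposed new step, is at risk from oxidation of the free phenols or of the electron-rich ring A by selenium, from over-oxidation to the enal, and from the statistical mono/bis distribution. The fallback sets out from 14 and uses known chemistry, two steps longer. Ac2O, pyridine and DMAP give 2-[4-acetoxy-3,5-bis(3-methylbut-2-en-1-yl)phenyl]-3,6-dimethoxy-4-oxo-4H-chromene-5,7-diyl diacetate F7. Standard SeO2 (0.5 equiv)/t-BuOOH hydroxylation in CH2Cl2 gives 2-{4-acetoxy-3-[(2E)-4-hydroxy-3-methylbut-2-en-1-yl]-5-(3-methylbut-2-en-1-yl)phenyl}-3,6-dimethoxy-4-oxo-4H-chromene-5,7-diyl diacetate F8. K2CO3 in MeOH removes the three acetates, which comes back to the route at 15.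

**Further compounds**
F1 | step 3 | 2-[4-methoxy-3,5-bis(methoxymethoxy)phenyl]-4,4,5,5-tetramethyl-1,3,2-dioxaborolane | COCOc1cc(B2OC(C)(C)C(C)(C)O2)cc(OCOC)c1OC
F2 | step 3 | 4-methoxy-3,5-bis(methoxymethoxy)phenol | COCOc1cc(O)cc(OCOC)c1OC
F3 | step 3 | 2-bromo-4-methoxy-3,5-bis(methoxymethoxy)phenol | COCOc1cc(O)c(Br)c(OCOC)c1OC
F4 | step 3 | lithium 2-lithio-4-methoxy-3,5-bis(methoxymethoxy)phenolate | [Li]Oc1cc(OCOC)c(OC)c(OCOC)c1[Li]
F5 | step 6 | 4-(methoxymethoxy)-3,5-bis(3-methylbut-2-en-1-yl)benzoic acid | COCOc1c(CC=C(C)C)cc(C(=O)O)cc1CC=C(C)C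
F6 | step 6 | 2-(methoxyacetyl)-4-methoxy-3,5-bis(methoxymethoxy)phenyl 4-(methoxymethoxy)-3,5-bis(3-methylbut-2-en-1-yl)benzoate | COCC(=O)c1c(OC(=O)c2cc(CC=C(C)C)c(OCOC)c(CC=C(C)C)c2)cc(OCOC)c(OC)c1OCOC
F7 | step 8 | 2-[4-acetoxy-3,5-bis(3-methylbut-2-en-1-yl)phenyl]-3,6-dimethoxy-4-oxo-4H-chromene-5,7-diyl diacetate | COc1c(OC(C)=O)cc2oc(-c3cc(CC=C(C)C)c(OC(C)=O)c(CC=C(C)C)c3)c(OC)c(=O)c2c1OC(C)=O
F8 | step 8 | 2-{4-acetoxy-3-[(2E)-4-hydroxy-3-methylbut-2-en-1-yl]-5-(3-methylbut-2-en-1-yl)phenyl}-3,6-dimethoxy-4-oxo-4H-chromene-5,7-diyl diacetate | COc1c(OC(C)=O)cc2oc(-c3cc(CC=C(C)C)c(OC(C)=O)c(C/C=C(\C)CO)c3)c(OC)c(=O)c2c1OC(C)=O
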